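**Retrosynthetic overview**
- Target ⇒ C20 allylic alcohol + Meldrum's acid (half-ester made last).
- Each E-trisubstituted alkene ⇒ a β-keto ester (Z-enol phosphate, Me2CuLi, then DIBAL-H); the second β-keto ester ⇒ C15 allylic bromide + methyl acetoacetate dianion.
- Key C–C bond: the first β-keto ester ⇒ crossed decarboxylative Claisen condensation of the ring-bearing C12 acyl imidazolide with magnesium methyl malonate.
- Ring C12 acid ⇒ Grignard/CO2 homologation of a C11 ester, which comes from a Johnson–Claisen rearrangement that carries a CBS-set carbinol centre onto the ring carbon; exocyclic methylene ⇒ allylsilane protodesilylation.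
- Rings: the only ring is not built; it is bought as 4,4-dimethylcyclohex-2-en-1-one and carried through.

Assumption: the SMILES is read as (S) at the ring carbon with both chain alkenes E; ordinary catalogue reagents count as commercial.

**Route**

Step 1
Reactants: 1 4,4-dimethylcyclohex-2-en-1-one
Product: 2 2-iodo-4,4-dimethylcyclohex-2-en-1-one
Conditions: I2 (1.5 equiv), pyridine/CH2Cl2 1:1, 0 °C → rt, 12 h
Reagents that add atoms: iodine, II
Why: Baylis–Hillman-type α-iodination of an enone, in which pyridine adds reversibly in conjugate fashion, the enolate so formed is iodinated and E1cB loss of pyridine regenerates the enone, so only the α-vinylic carbon is substituted.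

Step 2
Reactants: 2 2-iodo-4,4-dimethylcyclohex-2-en-1-one
Product: 3 (1R)-2-iodo-4,4-dimethylcyclohex-2-en-1-ol
Conditions: (S)-Me-CBS oxazaborolidine (C18H20BNO, 10 mol %), BH3·SMe2 (1.0 equiv), THF, −20 °C, slow addition of 2; MeOH quench
Reagents that add atoms: none
Why: Corey–Bakshi–Shibata reduction, in which the α-iodovinyl carbon acts as the large carbonyl substituent so that the (S)-oxazaborolidine–BH3 complex delivers hydride to the face giving the (R)-carbinol (α-halo enones typically give ≥95 % ee) with clean 1,2-selectivity.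

Step 3
Reactants: 3 (1R)-2-iodo-4,4-dimethylcyclohex-2-en-1-ol
Product: 5 (1R)-4,4-dimethyl-2-[(trimethylsilyl)methyl]cyclohex-2-en-1-ol, via chloromagnesium alkoxide 4 (not isolated)
Conditions: Me3SiCH2MgCl (3 equiv), Pd(PPh3)4 (5 mol %), THF, 0 → 50 °C; aq. NH4Cl
Reagents that add atoms: (trimethylsilyl)methylmagnesium chloride, C[Si](C)(C)C[Mg]Cl
Why: Kumada–Corriu cross-coupling under zerovalent palladium catalysis, in which the first equivalent of Grignard reagent only deprotonates the hydroxyl and the second transfers the β-hydrogen-free CH2SiMe3 group to the vinyl iodide, leaving the carbinol stereocentre untouched.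

Step 4
Reactants: 5 (1R)-4,4-dimethyl-2-[(trimethylsilyl)methyl]cyclohex-2-en-1-ol; 6 triethyl orthoacetate
Product: 9 ethyl 2-[(1S)-6,6-dimethyl-2-[(trimethylsilyl)methyl]cyclohex-2-en-1-yl]acetate, via mixed orthoester 7 (not isolated), via ketene acetal 8 (not isolated)
Conditions: 6 (8 equiv, as solvent), EtCO2H (5 mol %), 140 °C, EtOH distilled off, 8–12 h
Reagents that add atoms: none
Why: Johnson–Claisen (orthoester) rearrangement, whose [3,3] shift is suprafacial across the cyclohexenyl unit so that the new C–C bond forms on the ring face that carried the C–O bond, converting the (R)-carbinol centre completely into the (S)-configured ring carbon next to the gem-dimethyl group while the double bond moves to the silylmethyl-bearing carbon.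

Step 5
Reactants: 9 ethyl 2-[(1S)-6,6-dimethyl-2-[(trimethylsilyl)methyl]cyclohex-2-en-1-yl]acetate
Product: 10 ethyl 2-[(1S)-2,2-dimethyl-6-methylidenecyclohexyl]acetate
Conditions: CF3CO2H (2 equiv), CH2Cl2, −20 → 0 °C, 20 min; poured into ice-cold aq. NaHCO3
Reagents that add atoms: none
Why: Protodesilylation of an allylsilane (SE2'), in which protonation of the ring CH terminus gives a β-silyl-stabilised cation that loses the silyl group, so the double bond ends regiospecifically in the exocyclic position and the adjacent stereocentre is not touched.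

Step 6
Reactants: 10 ethyl 2-[(1S)-2,2-dimethyl-6-methylidenecyclohexyl]acetate
Product: 11 2-[(1S)-2,2-dimethyl-6-methylidenecyclohexyl]ethan-1-ol
Conditions: LiAlH4 (1.0 equiv), Et2O, 0 °C; H2O, 15 % aq. NaOH
Reagents that add atoms: none
Why: Hydride reduction of the ester to the primary alcohol, to which the isolated 1,1-disubstituted alkene and the allylic stereocentre are inert.

Step 7
Reactants: 11 2-[(1S)-2,2-dimethyl-6-methylidenecyclohexyl]ethan-1-ol
Product: 12 (2S)-2-(2-bromoethyl)-1,1-dimethyl-3-methylidenecyclohexane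
Conditions: CBr4 (1.2 equiv), PPh3 (1.25 equiv), CH2Cl2, 0 °C
Reagents that add atoms: carbon tetrabromide, BrC(Br)(Br)Br
Why: Appel bromination, an SN2 displacement of the alkoxyphosphonium ion at an unhindered primary carbon under neutral conditions that cannot isomerise the exocyclic alkene.

Step 8
Reactants: 12 (2S)-2-(2-bromoethyl)-1,1-dimethyl-3-methylidenecyclohexane
Product: 14 3-[(1S)-2,2-dimethyl-6-methylidenecyclohexyl]propanoic acid, via Grignard reagent 13 (not isolated)
Conditions: Mg turnings (crystal of I2), THF, 45 °C; then dry CO2, −20 °C → rt; cold 1 M HCl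
Reagents that add atoms: carbon dioxide, O=C=O
Why: Grignard formation followed by carboxylation, in which the primary alkylmagnesium bromide adds to CO2 to give the one-carbon-homologated acid while the remote alkene and stereocentre stay intact.

Step 9 (key step)
Reactants: 14 3-[(1S)-2,2-dimethyl-6-methylidenecyclohexyl]propanoic acid; 15 potassium methyl malonate
Product: 18 methyl 5-[(1S)-2,2-dimethyl-6-methylidenecyclohexyl]-3-oxopentanoate, via magnesium methyl malonate 16 (not isolated), via acyl imidazolide 17 (not isolated)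
Conditions: 14, CDI (1.2 equiv), THF, rt, 2 h; separately 15 (2.2 equiv), MgCl2 (1.1 equiv), THF, 50 °C, 4 h; combine, rt → 40 °C, 16 h; cold 0.5 M HCl
Reagents that add atoms: none
Why: Crossed decarboxylative Claisen condensation (Masamune–Brooks), in which the magnesium malonate half-ester is C-acylated by the acyl imidazolide and then loses CO2, joining the ring-bearing C12 acyl fragment to the two-carbon ester fragment as the β-keto ester under nearly neutral conditions that cannot isomerise the ring alkene or touch the stereocentre.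

Step 10
Reactants: 18 methyl 5-[(1S)-2,2-dimethyl-6-methylidenecyclohexyl]-3-oxopentanoate
Product: 20 methyl (2Z)-3-[(diethoxyphosphoryl)oxy]-5-[(1S)-2,2-dimethyl-6-methylidenecyclohexyl]pent-2-enoate, via sodium enolate 19 (not isolated)
Conditions: NaH (1.1 equiv), Et2O, 0 °C; then (EtO)2P(O)Cl (1.1 equiv), 0 °C → rt
Reagents that add atoms: diethyl chlorophosphate, CCOP(=O)(Cl)OCC
Why: O-Phosphorylation of a β-keto ester enolate, in which the sodium enolate is held by chelation in the Z geometry in ether so that trapping on oxygen gives the (Z)-enol phosphate selectively.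

Step 11
Reactants: 20 methyl (2Z)-3-[(diethoxyphosphoryl)oxy]-5-[(1S)-2,2-dimethyl-6-methylidenecyclohexyl]pent-2-enoate
Product: 21 methyl (2E)-5-[(1S)-2,2-dimethyl-6-methylidenecyclohexyl]-3-methylpent-2-enoate
Conditions: Me2CuLi (2.5 equiv, from CuI and MeLi, Et2O, 0 °C), Et2O, −78 → −45 °C, 2 h; aq. NH4Cl
Reagents that add atoms: lithium dimethylcuprate, [Li+].C[Cu-]C
Why: Stereospecific cuprate substitution of a β-phosphoryloxy enoate (conjugate addition–elimination, the enol phosphate olefin synthesis), which replaces the phosphate by methyl with retention and so fixes the E trisubstituted alkene.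

Step 12
Reactants: 21 methyl (2E)-5-[(1S)-2,2-dimethyl-6-methylidenecyclohexyl]-3-methylpent-2-enoate
Product: 22 (2E)-5-[(1S)-2,2-dimethyl-6-methylidenecyclohexyl]-3-methylpent-2-en-1-ol
Conditions: i-Bu2AlH (2.5 equiv), CH2Cl2, −78 → 0 °C; aq. KNaC4H4O6
Reagents that add atoms: none
Why: DIBAL-H 1,2-reduction of the α,β-unsaturated ester to the allylic alcohol, which does not disturb the alkene geometry or the exocyclic methylene.

Step 13
Reactants: 22 (2E)-5-[(1S)-2,2-dimethyl-6-methylidenecyclohexyl]-3-methylpent-2-en-1-ol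
Product: 23 (2S)-2-[(3E)-5-bromo-3-methylpent-3-en-1-yl]-1,1-dimethyl-3-methylidenecyclohexane
Conditions: CBr4 (1.2 equiv), PPh3 (1.25 equiv), CH2Cl2, −20 → 0 °C; used crude after pentane/silica filtration
Reagents that add atoms: carbon tetrabromide, BrC(Br)(Br)Br
Why: Appel bromination of a primary allylic alcohol, a neutral SN2 process that gives the allylic bromide without allylic transposition or E/Z scrambling.

Step 14
Reactants: 23 (2S)-2-[(3E)-5-bromo-3-methylpent-3-en-1-yl]-1,1-dimethyl-3-methylidenecyclohexane; 24 methyl acetoacetate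
Product: 26 methyl (6E)-9-[(1S)-2,2-dimethyl-6-methylidenecyclohexyl]-7-methyl-3-oxonon-6-enoate, via acetoacetate dianion 25 (not isolated)
Conditions: 24 (1.5 equiv), NaH (1.6 equiv), THF, 0 °C; n-BuLi (1.55 equiv), 0 °C; then 23, 0 °C → rt; cold 0.5 M HCl
Reagents that add atoms: none
Why: γ-Alkylation of the acetoacetate dianion, in which the more reactive terminal carbanion displaces the primary allylic bromide by SN2 with the E alkene retained, giving the next β-keto ester.

Step 15
Reactants: 26 methyl (6E)-9-[(1S)-2,2-dimethyl-6-methylidenecyclohexyl]-7-methyl-3-oxonon-6-enoate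
Product: 28 methyl (2Z,6E)-3-[(diethoxyphosphoryl)oxy]-9-[(1S)-2,2-dimethyl-6-methylidenecyclohexyl]-7-methylnona-2,6-dienoate, via sodium enolate 27 (not isolated)
Conditions: NaH (1.1 equiv), Et2O, 0 °C; then (EtO)2P(O)Cl (1.1 equiv), 0 °C → rt
Reagents that add atoms: diethyl chlorophosphate, CCOP(=O)(Cl)OCC
Why: O-Phosphorylation of the chelated Z sodium enolate of the β-keto ester, which again gives the (Z)-enol phosphate selectively.

Step 16
Reactants: 28 methyl (2Z,6E)-3-[(diethoxyphosphoryl)oxy]-9-[(1S)-2,2-dimethyl-6-methylidenecyclohexyl]-7-methylnona-2,6-dienoate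
Product: 29 methyl (2E,6E)-9-[(1S)-2,2-dimethyl-6-methylidenecyclohexyl]-3,7-dimethylnona-2,6-dienoate
Conditions: Me2CuLi (2.5 equiv, from CuI and MeLi), Et2O, −78 → −45 °C, 2 h; aq. NH4Cl
Reagents that add atoms: lithium dimethylcuprate, [Li+].C[Cu-]C
Why: Stereoretentive cuprate substitution of the enol phosphate (conjugate addition–elimination), which sets the second E trisubstituted alkene.

Step 17
Reactants: 29 methyl (2E,6E)-9-[(1S)-2,2-dimethyl-6-methylidenecyclohexyl]-3,7-dimethylnona-2,6-dienoate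
Product: 30 (2E,6E)-9-[(1S)-2,2-dimethyl-6-methylidenecyclohexyl]-3,7-dimethylnona-2,6-dien-1-ol
Conditions: i-Bu2AlH (2.5 equiv), CH2Cl2, −78 → 0 °C; aq. KNaC4H4O6
Reagents that add atoms: none
Why: DIBAL-H 1,2-reduction of the enoate to the primary allylic alcohol with all three alkenes unchanged.

Step 18
Reactants: 30 (2E,6E)-9-[(1S)-2,2-dimethyl-6-methylidenecyclohexyl]-3,7-dimethylnona-2,6-dien-1-ol; 31 Meldrum's acid
Product: 32 3-{[(2E,6E)-9-[(1S)-2,2-dimethyl-6-methylidenecyclohexyl]-3,7-dimethylnona-2,6-dien-1-yl]oxy}-3-oxopropanoic acid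
Conditions: 31 (1.2 equiv), toluene, 85 °C, 4 h
Reagents that add atoms: none
Why: Alcoholysis of Meldrum's acid (acyl transfer with loss of acetone), in which the primary allylic alcohol opens the activated cyclic diester and gives the malonic half-ester directly without a protecting group.

**Compound list**

1 | 4,4-dimethylcyclohex-2-en-1-one | O=C1CCC(C)(C)C=C1 | starting material
2 | 2-iodo-4,4-dimethylcyclohex-2-en-1-one | O=C1CCC(C)(C)C=C1I | intermediate
3 | (1R)-2-iodo-4,4-dimethylcyclohex-2-en-1-ol | O[C@@H]1CCC(C)(C)C=C1I | intermediate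
4 | chloromagnesium (1R)-2-iodo-4,4-dimethylcyclohex-2-en-1-olate | Cl[Mg]O[C@@H]1CCC(C)(C)C=C1I | intermediate
5 | (1R)-4,4-dimethyl-2-[(trimethylsilyl)methyl]cyclohex-2-en-1-ol | O[C@@H]1CCC(C)(C)C=C1C[Si](C)(C)C | intermediate
6 | triethyl orthoacetate (1,1,1-triethoxyethane) | CC(OCC)(OCC)OCC | starting material
7 | {[(6R)-6-(1,1-diethoxyethoxy)-3,3-dimethylcyclohex-1-en-1-yl]methyl}trimethylsilane | CC(OCC)(OCC)O[C@@H]1CCC(C)(C)C=C1C[Si](C)(C)C | intermediate
8 | {[(6R)-6-[(1-ethoxyethenyl)oxy]-3,3-dimethylcyclohex-1-en-1-yl]methyl}trimethylsilane | C=C(OCC)O[C@@H]1CCC(C)(C)C=C1C[Si](C)(C)C | intermediate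
9 | ethyl 2-[(1S)-6,6-dimethyl-2-[(trimethylsilyl)methyl]cyclohex-2-en-1-yl]acetate | C[Si](C)(C)CC1=CCCC(C)(C)[C@@H]1CC(=O)OCC | intermediate
10 | ethyl 2-[(1S)-2,2-dimethyl-6-methylidenecyclohexyl]acetate | C=C1CCCC(C)(C)[C@@H]1CC(=O)OCC | intermediate
11 | 2-[(1S)-2,2-dimethyl-6-methylidenecyclohexyl]ethan-1-ol | C=C1CCCC(C)(C)[C@@H]1CCO | intermediate
12 | (2S)-2-(2-bromoethyl)-1,1-dimethyl-3-methylidenecyclohexane | C=C1CCCC(C)(C)[C@@H]1CCBr | intermediate
13 | {2-[(1S)-2,2-dimethyl-6-methylidenecyclohexyl]ethyl}magnesium bromide | C=C1CCCC(C)(C)[C@@H]1CC[Mg]Br | intermediate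
14 | 3-[(1S)-2,2-dimethyl-6-methylidenecyclohexyl]propanoic acid | C=C1CCCC(C)(C)[C@@H]1CCC(=O)O | intermediate
15 | potassium methyl malonate (potassium 3-methoxy-3-oxopropanoate) | [K+].[O-]C(=O)CC(=O)OC | starting material
16 | magnesium bis(3-methoxy-3-oxopropanoate) | [Mg+2].[O-]C(=O)CC(=O)OC.[O-]C(=O)CC(=O)OC | intermediate
17 | 3-[(1S)-2,2-dimethyl-6-methylidenecyclohexyl]-1-(1H-imidazol-1-yl)propan-1-one | C=C1CCCC(C)(C)[C@@H]1CCC(=O)n1ccnc1 | intermediate
18 | methyl 5-[(1S)-2,2-dimethyl-6-methylidenecyclohexyl]-3-oxopentanoate | C=C1CCCC(C)(C)[C@@H]1CCC(=O)CC(=O)OC | intermediate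
19 | sodium (2Z)-5-[(1S)-2,2-dimethyl-6-methylidenecyclohexyl]-1-methoxy-1-oxopent-2-en-3-olate | C=C1CCCC(C)(C)[C@@H]1CC/C([O-])=C/C(=O)OC.[Na+] | intermediate
20 | methyl (2Z)-3-[(diethoxyphosphoryl)oxy]-5-[(1S)-2,2-dimethyl-6-methylidenecyclohexyl]pent-2-enoate | C=C1CCCC(C)(C)[C@@H]1CC/C(OP(=O)(OCC)OCC)=C/C(=O)OC | intermediate
21 | methyl (2E)-5-[(1S)-2,2-dimethyl-6-methylidenecyclohexyl]-3-methylpent-2-enoate | C=C1CCCC(C)(C)[C@@H]1CC/C(C)=C/C(=O)OC | intermediate
22 | (2E)-5-[(1S)-2,2-dimethyl-6-methylidenecyclohexyl]-3-methylpent-2-en-1-ol | C=C1CCCC(C)(C)[C@@H]1CC/C(C)=C/CO | intermediate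
23 | (2S)-2-[(3E)-5-bromo-3-methylpent-3-en-1-yl]-1,1-dimethyl-3-methylidenecyclohexane | C=C1CCCC(C)(C)[C@@H]1CC/C(C)=C/CBr | intermediate
24 | methyl acetoacetate (methyl 3-oxobutanoate) | CC(=O)CC(=O)OC | starting material
25 | lithium sodium 1-methoxybuta-1,3-diene-1,3-diolate (dianion of methyl acetoacetate) | C=C([O-])C=C([O-])OC.[Li+].[Na+] | intermediate
26 | methyl (6E)-9-[(1S)-2,2-dimethyl-6-methylidenecyclohexyl]-7-methyl-3-oxonon-6-enoate | C=C1CCCC(C)(C)[C@@H]1CC/C(C)=C/CCC(=O)CC(=O)OC | intermediate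
27 | sodium (2Z,6E)-9-[(1S)-2,2-dimethyl-6-methylidenecyclohexyl]-1-methoxy-7-methyl-1-oxonona-2,6-dien-3-olate | C=C1CCCC(C)(C)[C@@H]1CC/C(C)=C/CC/C([O-])=C/C(=O)OC.[Na+] | intermediate
28 | methyl (2Z,6E)-3-[(diethoxyphosphoryl)oxy]-9-[(1S)-2,2-dimethyl-6-methylidenecyclohexyl]-7-methylnona-2,6-dienoate | C=C1CCCC(C)(C)[C@@H]1CC/C(C)=C/CC/C(OP(=O)(OCC)OCC)=C/C(=O)OC | intermediate
29 | methyl (2E,6E)-9-[(1S)-2,2-dimethyl-6-methylidenecyclohexyl]-3,7-dimethylnona-2,6-dienoate | C=C1CCCC(C)(C)[C@@H]1CC/C(C)=C/CC/C(C)=C/C(=O)OC | intermediate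
30 | (2E,6E)-9-[(1S)-2,2-dimethyl-6-methylidenecyclohexyl]-3,7-dimethylnona-2,6-dien-1-ol | C=C1CCCC(C)(C)[C@@H]1CC/C(C)=C/CC/C(C)=C/CO | intermediate
31 | Meldrum's acid (2,2-dimethyl-1,3-dioxane-4,6-dione) | CC1(C)OC(=O)CC(=O)O1 | starting material
32 | 3-{[(2E,6E)-9-[(1S)-2,2-dimethyl-6-methylidenecyclohexyl]-3,7-dimethylnona-2,6-dien-1-yl]oxy}-3-oxopropanoic acid | C=C1CCCC(C)(C)[C@@H]1CC/C(C)=C/CC/C(C)=C/COC(=O)CC(=O)O | target

**Totals and risks**

Total step count: 18. Longest linear sequence: 18 steps (1 → 32).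

Most likely to fail, first: step 4. The [3,3] bond forms at a ring carbon flanked by the quaternary centre, and the allylsilane must survive 140 °C with a trace of acid. Fallback, setting out from 5 and coming back at 9: acetylation (Ac2O, pyridine, DMAP) gives the allylic acetate F1. LDA then Me3SiCl/Et3N in THF at −78 °C gives the silyl ketene acetal F2. On warming to rt–60 °C this rearranges (Ireland–Claisen, same suprafacial transfer, no acid) to the trimethylsilyl ester F3. Aqueous work-up gives the acid F4, and EtI/K2CO3 in DMF returns ester 9.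

Second: step 5. Acid could move the exocyclic alkene into the ring (the tetrasubstituted isomer would erase the stereocentre) or let the ester capture the cation. Fallback, setting out from 3 and coming back at 10: 3 and 6 under the step 4 conditions give, through the mixed orthoester F5 and the ketene acetal F6, the vinyl iodide ester F7. Stille coupling with Bu3SnCH2OH (Pd(PPh3)4, dioxane, 90 °C) gives the hydroxymethyl ester F8, and ClCO2Me/pyridine gives the allylic methyl carbonate F9. Formate hydrogenolysis (Pd(OAc)2 and PBu3 1:1, HCO2NH4, dioxane, 80 °C) then delivers hydride to the ring carbon with allylic transposition and gives 10 under neutral conditions.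

Third: step 18. The free malonic acid at 85 °C could isomerise the exocyclic alkene or ionise the allylic ester. Fallback, setting out from 30 and coming back at 32: 31 heated with 2-(trimethylsilyl)ethanol (toluene, 100 °C) gives 2-(trimethylsilyl)ethyl hydrogen malonate F10. Coupling with 30 (EDC·HCl, DMAP, CH2Cl2, 0 °C → rt) gives the mixed malonate diester F11. Bu4NF in THF at 0 °C → rt cleaves the silylethyl ester by fragmentation and, after a pH 4 buffer wash, gives 32.

**Further compounds**

F1 | step 4 | (1R)-4,4-dimethyl-2-[(trimethylsilyl)methyl]cyclohex-2-en-1-yl acetate | CC(=O)O[C@@H]1CCC(C)(C)C=C1C[Si](C)(C)C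
F2 | step 4 | {[(6R)-3,3-dimethyl-6-({1-[(trimethylsilyl)oxy]ethenyl}oxy)cyclohex-1-en-1-yl]methyl}trimethylsilane | C=C(O[Si](C)(C)C)O[C@@H]1CCC(C)(C)C=C1C[Si](C)(C)C
F3 | step 4 | trimethylsilyl 2-[(1S)-6,6-dimethyl-2-[(trimethylsilyl)methyl]cyclohex-2-en-1-yl]acetate | C[Si](C)(C)CC1=CCCC(C)(C)[C@@H]1CC(=O)O[Si](C)(C)C
F4 | step 4 | 2-[(1S)-6,6-dimethyl-2-[(trimethylsilyl)methyl]cyclohex-2-en-1-yl]acetic acid | C[Si](C)(C)CC1=CCCC(C)(C)[C@@H]1CC(=O)O
F5 | step 5 | (6R)-6-(1,1-diethoxyethoxy)-1-iodo-3,3-dimethylcyclohex-1-ene | CC(OCC)(OCC)O[C@@H]1CCC(C)(C)C=C1I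
F6 | step 5 | (6R)-6-[(1-ethoxyethenyl)oxy]-1-iodo-3,3-dimethylcyclohex-1-ene | C=C(OCC)O[C@@H]1CCC(C)(C)C=C1I
F7 | step 5 | ethyl 2-[(1S)-2-iodo-6,6-dimethylcyclohex-2-en-1-yl]acetate | IC1=CCCC(C)(C)[C@@H]1CC(=O)OCC
F8 | step 5 | ethyl 2-[(1S)-2-(hydroxymethyl)-6,6-dimethylcyclohex-2-en-1-yl]acetate | OCC1=CCCC(C)(C)[C@@H]1CC(=O)OCC
F9 | step 5 | ethyl 2-[(1S)-2-{[(methoxycarbonyl)oxy]methyl}-6,6-dimethylcyclohex-2-en-1-yl]acetate | COC(=O)OCC1=CCCC(C)(C)[C@@H]1CC(=O)OCC
F10 | step 18 | 3-oxo-3-[2-(trimethylsilyl)ethoxy]propanoic acid | C[Si](C)(C)CCOC(=O)CC(=O)O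
F11 | step 18 | (2E,6E)-9-[(1S)-2,2-dimethyl-6-methylidenecyclohexyl]-3,7-dimethylnona-2,6-dien-1-yl 2-(trimethylsilyl)ethyl propanedioate | C=C1CCCC(C)(C)[C@@H]1CC/C(C)=C/CC/C(C)=C/COC(=O)CC(=O)OCC[Si](C)(C)C
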